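## Retrosynthetic overview

1. Target ⇐ oxidation of the C14 enal to the acid ⇐ esterification of C8–OH with (2R,3R)-epoxyangelic acid (made separately by Sharpless epoxidation).
2. Ten-membered carbocycle (last ring) ⇐ ring-closing metathesis at C1=C10 of a seco-diene that already carries both oxiranes and the trans-γ-lactone.
3. trans-γ-Lactone plus free C9–OH ⇐ translactonisation of an α-methylene-δ-lactone; 4,5-oxirane (C3 and C6 cis) ⇐ C6–OH-directed epoxidation of a (Z)-trisubstituted olefin.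
4. Key C6–C7 bond ⇐ intermolecular Zn-mediated carbonyl allylation of (Z)-enal fragment A (C1–C6, cis-vinyloxirane) by cyclic allylic bromide fragment B (C7–C14).
5. Ring order: δ-lactone (fragment B) and 2,3-oxirane (fragment A) → 4,5-oxirane → γ-lactone (δ-lactone opened) → ten-membered ring; the side-chain oxirane is made separately.

Assumption: locants C1–C15 follow germacrane numbering (C1=C10 with C14 on C10; C2/C3 and C4/C5 oxiranes with C15 on C4; C6 lactone carbinol; C11=C13; C12 lactone carbonyl), and 1, 2, 6, 12, 15, 19, 24, (+)-Ipc2BOMe and Me2BBr are bought.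

## Fragment A (C1–C6)

Step 1
Reactants: 1 (tert-butyldimethylsilyloxy)acetaldehyde; 2 ethyl 2-[bis(2,2,2-trifluoroethoxy)phosphoryl]propanoate
Product: 3 ethyl (2Z)-4-[(tert-butyldimethylsilyl)oxy]-2-methylbut-2-enoate
Conditions: KN(SiMe3)2, 18-crown-6, THF, −78 °C
Reagents that add atoms: none
Why: Still–Gennari olefination, in which the electron-poor bis(trifluoroethyl) phosphonate and the dissociated potassium ion make the kinetic oxaphosphetane collapse before it equilibrates, gives the (Z)-trisubstituted enoate with the ester carbon (future C3) cis to the CH2O carbon (future C6).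

Step 2
Reactants: 3 ethyl (2Z)-4-[(tert-butyldimethylsilyl)oxy]-2-methylbut-2-enoate
Product: 4 (2Z)-4-[(tert-butyldimethylsilyl)oxy]-2-methylbut-2-en-1-ol
Conditions: i-Bu2AlH (2.2 equiv), CH2Cl2, −78 °C to −20 °C
Reagents that add atoms: none
Why: Hydride reduction of the conjugated ester gives the allylic alcohol by 1,2-addition only, without touching the silyl ether or the (Z)-alkene.

Step 3
Reactants: 4 (2Z)-4-[(tert-butyldimethylsilyl)oxy]-2-methylbut-2-en-1-ol
Product: 5 (2Z)-4-[(tert-butyldimethylsilyl)oxy]-2-methylbut-2-enal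
Conditions: MnO2, CH2Cl2, 0 °C, used at once
Reagents that add atoms: none
Why: MnO2 allylic oxidation is neutral and heterogeneous, so the (Z)-2-methyl enal is formed without the acid or base that would isomerise it to the (E)-isomer.

Step 4
Reactants: 5 (2Z)-4-[(tert-butyldimethylsilyl)oxy]-2-methylbut-2-enal; 6 allyl chloride
Product: 8 (3S,4S,5Z)-7-[(tert-butyldimethylsilyl)oxy]-3-chloro-5-methylhepta-1,5-dien-4-ol, via (Z)-γ-chloroallyldiisopinocampheylborane 7 (not isolated)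
Conditions: 6, LiN(c-C6H11)2, (+)-Ipc2BOMe [from (−)-α-pinene], BF3·OEt2, Et2O, −95 °C; then 5, −95 °C; then HOCH2CH2NH2
Reagents that add atoms: none
Why: Oehlschlager–Brown asymmetric γ-chloroallylboration (carbonyl allylation through a closed chair transition state) in which the (Z)-borane gives the syn chlorohydrin and the Ipc groups from (−)-α-pinene select the aldehyde face that sets C3 and C2 as (4S,3S).

Step 5
Reactants: 8 (3S,4S,5Z)-7-[(tert-butyldimethylsilyl)oxy]-3-chloro-5-methylhepta-1,5-dien-4-ol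
Product: 9 tert-butyl({(2Z)-3-[(2S,3R)-3-ethenyloxiran-2-yl]but-2-en-1-yl}oxy)dimethylsilane
Conditions: DBU, CH2Cl2, 20 °C (keep below 25 °C)
Reagents that add atoms: none
Why: Intramolecular Williamson (SN2) closure with inversion at the chlorine-bearing carbon converts the syn chlorohydrin into the cis-2,3-oxirane without touching the silyl ether or the alkene geometry.

Step 6
Reactants: 9 tert-butyl({(2Z)-3-[(2S,3R)-3-ethenyloxiran-2-yl]but-2-en-1-yl}oxy)dimethylsilane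
Product: 10 (2Z)-3-[(2S,3R)-3-ethenyloxiran-2-yl]but-2-en-1-ol
Conditions: Bu4NF/AcOH 1:1, THF, 0 °C
Reagents that add atoms: none
Why: Acetic acid-buffered fluoride desilylation is neither acidic nor alkoxide-forming, so the vinyl oxirane survives and the freed hydroxyl, which is cis to the oxirane, does not open it.

Step 7
Reactants: 10 (2Z)-3-[(2S,3R)-3-ethenyloxiran-2-yl]but-2-en-1-ol
Product: 11 (2Z)-3-[(2S,3R)-3-ethenyloxiran-2-yl]but-2-enal
Conditions: MnO2, CH2Cl2, 0 °C to 20 °C, used at once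
Reagents that add atoms: none
Why: MnO2 allylic oxidation is neutral and chemoselective for the primary allylic alcohol, giving the C6 enal with the (Z)-geometry (as in nerol to neral) and the oxirane intact.

## Fragment B (C7–C14)

Step 8
Reactants: 12 2-methylidenepropane-1,3-diol
Product: 13 2-{[(tert-butyldiphenylsilyl)oxy]methyl}prop-2-en-1-ol
Conditions: NaH (1.0 equiv), THF, 0 °C; then t-BuPh2SiCl
Reagents that add atoms: tert-butyl(chloro)diphenylsilane (CC(C)(C)[Si](Cl)(c1ccccc1)c1ccccc1)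
Why: Monosilylation of a symmetrical diol through its sparingly soluble mono-sodium alkoxide (McDougal protocol) protects only one hydroxyl, the future C14–O.

Step 9
Reactants: 13 2-{[(tert-butyldiphenylsilyl)oxy]methyl}prop-2-en-1-ol
Product: 14 2-{[(tert-butyldiphenylsilyl)oxy]methyl}prop-2-enal
Conditions: MnO2, CH2Cl2, 20 °C
Reagents that add atoms: none
Why: MnO2 allylic oxidation gives the 2-substituted acrolein (C9 aldehyde) under neutral conditions that spare the silyl ether.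

Step 10
Reactants: 15 allyl alcohol
Product: 16 3-(methoxymethoxy)prop-1-ene
Conditions: MeOCH2Cl, i-Pr2NEt, CH2Cl2, 0 °C to 20 °C
Reagents that add atoms: chloromethyl methyl ether (COCCl)
Why: O-alkylation (acetal ether formation) of a primary alcohol with an α-chloro ether is fast and clean with a hindered amine base.

Step 11
Reactants: 14 2-{[(tert-butyldiphenylsilyl)oxy]methyl}prop-2-enal; 16 3-(methoxymethoxy)prop-1-ene
Product: 18 (3S,4S)-2-{[(tert-butyldiphenylsilyl)oxy]methyl}-4-(methoxymethoxy)hexa-1,5-dien-3-ol, via (Z)-γ-(methoxymethoxy)allyldiisopinocampheylborane 17 (not isolated)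
Conditions: 16, s-BuLi, THF, −78 °C; (+)-Ipc2BOMe [from (−)-α-pinene]; BF3·OEt2; then 14, −78 °C; then HOCH2CH2NH2
Reagents that add atoms: none
Why: Brown asymmetric γ-alkoxyallylboration (carbonyl allylation, chair transition state) in which the (Z)-γ-alkoxyallylborane gives the syn 1,2-diol monoether and the Ipc groups from (−)-α-pinene set C9 and C8 as (3S,4S).

Step 12
Reactants: 18 (3S,4S)-2-{[(tert-butyldiphenylsilyl)oxy]methyl}-4-(methoxymethoxy)hexa-1,5-dien-3-ol; 19 2-(bromomethyl)prop-2-enoic acid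
Product: 20 (3S,4S)-2-{[(tert-butyldiphenylsilyl)oxy]methyl}-4-(methoxymethoxy)hexa-1,5-dien-3-yl 2-(bromomethyl)prop-2-enoate
Conditions: DCC, DMAP (5 mol%), CH2Cl2, 0 °C
Reagents that add atoms: none
Why: Steglich esterification acylates the only free hydroxyl (C9–OH) with retention, and the low DMAP loading at 0 °C keeps the allylic bromide intact.

Step 13
Reactants: 20 (3S,4S)-2-{[(tert-butyldiphenylsilyl)oxy]methyl}-4-(methoxymethoxy)hexa-1,5-dien-3-yl 2-(bromomethyl)prop-2-enoate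
Product: 21 (5S,6S)-3-(bromomethyl)-6-(3-{[tert-butyl(diphenyl)silyl]oxy}prop-1-en-2-yl)-5-(methoxymethoxy)-5,6-dihydro-2H-pyran-2-one
Conditions: second-generation Grubbs catalyst RuCl2(=CHPh)(PCy3)(H2IMes) (5 mol%), CH2Cl2 (5 mM), 40 °C
Reagents that add atoms: none
Why: Ring-closing metathesis loads on the monosubstituted vinyl group and closes onto the acrylate to give the only unstrained ring, the six-membered lactone with the C7=C11 alkene, leaving the stereocentres untouched so that the C8 oxygen and the C9 side chain are cis.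

Step 14
Reactants: 21 (5S,6S)-3-(bromomethyl)-6-(3-{[tert-butyl(diphenyl)silyl]oxy}prop-1-en-2-yl)-5-(methoxymethoxy)-5,6-dihydro-2H-pyran-2-one
Product: 22 (5S,6S)-3-(bromomethyl)-6-(3-{[tert-butyl(diphenyl)silyl]oxy}prop-1-en-2-yl)-5-hydroxy-5,6-dihydro-2H-pyran-2-one
Conditions: Me2BBr, CH2Cl2, −78 °C; then sat. aq NaHCO3
Reagents that add atoms: none
Why: Guindon acetal cleavage with a bromoborane removes the methoxymethyl ether at −78 °C while the silyl ether, lactone and allylic bromide survive, and it is done here because no oxirane is present yet.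

Step 15
Reactants: 22 (5S,6S)-3-(bromomethyl)-6-(3-{[tert-butyl(diphenyl)silyl]oxy}prop-1-en-2-yl)-5-hydroxy-5,6-dihydro-2H-pyran-2-one
Product: 23 (5S,6S)-3-(bromomethyl)-6-(3-{[tert-butyl(diphenyl)silyl]oxy}prop-1-en-2-yl)-5-[(triethylsilyl)oxy]-5,6-dihydro-2H-pyran-2-one
Conditions: Et3SiOTf, 2,6-lutidine, CH2Cl2, −78 °C
Reagents that add atoms: triethylsilyl trifluoromethanesulfonate (CC[Si](CC)(CC)OS(=O)(=O)C(F)(F)F)
Why: Silylation with a silyl triflate and a hindered base installs a fluoride-labile, sterically directing group on C8–O without displacing the allylic bromide.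

## Side-chain acid

Step 16
Reactants: 24 angelic acid [(2Z)-2-methylbut-2-enoic acid]
Product: 25 (2Z)-2-methylbut-2-en-1-ol
Conditions: LiAlH4, Et2O, 0 °C
Reagents that add atoms: none
Why: Hydride reduction of the carboxylic acid gives the allylic alcohol without touching or isomerising the trisubstituted (Z)-alkene.

Step 17
Reactants: 25 (2Z)-2-methylbut-2-en-1-ol
Product: 26 [(2S,3R)-2,3-dimethyloxiran-2-yl]methanol
Conditions: Ti(OiPr)4 (10 mol%), L-(+)-diethyl tartrate (12 mol%), t-BuOOH, 4 Å MS, CH2Cl2, −20 °C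
Reagents that add atoms: tert-butyl hydroperoxide (CC(C)(C)OO)
Why: Sharpless asymmetric epoxidation with L-(+)-tartrate delivers oxygen to the alkene face that gives the (2S)-epoxy alcohol, and the (Z)-geometry fixes the C3′-methyl cis to C1′, hence (2S,3R).

Step 18
Reactants: 26 [(2S,3R)-2,3-dimethyloxiran-2-yl]methanol
Product: 27 (2R,3R)-2,3-dimethyloxirane-2-carboxylic acid
Conditions: TEMPO (cat.), PhI(OAc)2, MeCN/H2O 1:1, 20 °C
Reagents that add atoms: water (O)
Why: Oxoammonium (TEMPO) oxidation takes the primary alcohol through the aldehyde hydrate to the acid under near-neutral conditions that leave the oxirane and both stereocentres untouched (the descriptor at C2′ changes only by priority).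

## Fragment union and endgame

Step 19
Reactants: 11 (2Z)-3-[(2S,3R)-3-ethenyloxiran-2-yl]but-2-enal; 23 (5S,6S)-3-(bromomethyl)-6-(3-{[tert-butyl(diphenyl)silyl]oxy}prop-1-en-2-yl)-5-[(triethylsilyl)oxy]-5,6-dihydro-2H-pyran-2-one
Product: 29 (4S,5S,6S)-6-(3-{[tert-butyl(diphenyl)silyl]oxy}prop-1-en-2-yl)-4-{(1R,2Z)-3-[(2S,3R)-3-ethenyloxiran-2-yl]-1-hydroxybut-2-en-1-yl}-3-methylidene-5-[(triethylsilyl)oxy]oxan-2-one, via allylzinc bromide 28 (not isolated)
Conditions: Zn dust, THF/sat. aq NH4Cl 2:1, 0 °C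
Reagents that add atoms: none
Why: Barbier-type carbonyl allylation (SE2′ at ring carbon C7 through a Zimmerman–Traxler chair) in which the endocyclic alkene locks the E-type allyl geometry so that C6–OH and C7 come out anti (the future trans-lactone), while the aldehyde enters anti to the cis-disposed C8–OSiEt3 and C9 substituents, which fixes C7 relative to C8.

Step 20
Reactants: 29 (4S,5S,6S)-6-(3-{[tert-butyl(diphenyl)silyl]oxy}prop-1-en-2-yl)-4-{(1R,2Z)-3-[(2S,3R)-3-ethenyloxiran-2-yl]-1-hydroxybut-2-en-1-yl}-3-methylidene-5-[(triethylsilyl)oxy]oxan-2-one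
Product: 30 (4S,5S,6S)-6-(3-{[tert-butyl(diphenyl)silyl]oxy}prop-1-en-2-yl)-4-[(S)-{(2R,3R)-3-[(2R,3R)-3-ethenyloxiran-2-yl]-3-methyloxiran-2-yl}(hydroxy)methyl]-3-methylidene-5-[(triethylsilyl)oxy]oxan-2-one
Conditions: mCPBA (1.1 equiv), NaHCO3, CH2Cl2, 0 °C
Reagents that add atoms: meta-chloroperoxybenzoic acid (OOC(=O)c1cccc(Cl)c1)
Why: Hydroxyl-directed (Henbest) epoxidation of the only electron-rich, OH-bearing alkene is stereospecific (C3 and C6 stay cis on the new oxirane), and A1,3 strain between C6 and the cis oxiranyl carbon C3 makes the peracid add syn to the hydrogen-bonded C6–OH, giving the threo epoxy alcohol with C4 and C5 both R.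

Step 21
Reactants: 30 (4S,5S,6S)-6-(3-{[tert-butyl(diphenyl)silyl]oxy}prop-1-en-2-yl)-4-[(S)-{(2R,3R)-3-[(2R,3R)-3-ethenyloxiran-2-yl]-3-methyloxiran-2-yl}(hydroxy)methyl]-3-methylidene-5-[(triethylsilyl)oxy]oxan-2-one
Product: 31 (4S,5S)-4-{(1S,2S)-3-({[tert-butyl(diphenyl)silyl]oxy}methyl)-2-hydroxy-1-[(triethylsilyl)oxy]but-3-en-1-yl}-5-{(2R,3R)-3-[(2R,3R)-3-ethenyloxiran-2-yl]-3-methyloxiran-2-yl}-3-methylideneoxolan-2-one
Conditions: DBU (0.2 equiv), CH2Cl2, 0 °C to 20 °C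
Reagents that add atoms: none
Why: Base-catalysed translactonisation (intramolecular transesterification, 5-exo attack of C6–O on C12, much faster than attack on an oxirane) moves the acyl group to the more stable γ-lactone, which is trans because C6 and C7 were set anti, and frees C9–OH selectively.

Step 22
Reactants: 31 (4S,5S)-4-{(1S,2S)-3-({[tert-butyl(diphenyl)silyl]oxy}methyl)-2-hydroxy-1-[(triethylsilyl)oxy]but-3-en-1-yl}-5-{(2R,3R)-3-[(2R,3R)-3-ethenyloxiran-2-yl]-3-methyloxiran-2-yl}-3-methylideneoxolan-2-one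
Product: 32 (4S,5S)-4-{(1S,2S)-2-acetoxy-3-({[tert-butyl(diphenyl)silyl]oxy}methyl)-1-[(triethylsilyl)oxy]but-3-en-1-yl}-5-{(2R,3R)-3-[(2R,3R)-3-ethenyloxiran-2-yl]-3-methyloxiran-2-yl}-3-methylideneoxolan-2-one
Conditions: Ac2O, pyridine, DMAP (cat.), CH2Cl2, 0 °C
Reagents that add atoms: acetic anhydride (CC(=O)OC(C)=O)
Why: Nucleophile-catalysed acylation of the single free hydroxyl puts the acetate on O9 with retention, the O8 silyl ether keeping the two oxygens differentiated.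

Step 23
Reactants: 32 (4S,5S)-4-{(1S,2S)-2-acetoxy-3-({[tert-butyl(diphenyl)silyl]oxy}methyl)-1-[(triethylsilyl)oxy]but-3-en-1-yl}-5-{(2R,3R)-3-[(2R,3R)-3-ethenyloxiran-2-yl]-3-methyloxiran-2-yl}-3-methylideneoxolan-2-one
Product: 33 (1(10)Z,2R,3R,4R,5R,6S,7S,8S,9S)-9-acetoxy-14-[(tert-butyldiphenylsilyl)oxy]-2,3:4,5-diepoxy-8-[(triethylsilyl)oxy]germacra-1(10),11(13)-dien-12,6-olide
Conditions: second-generation Hoveyda–Grubbs catalyst RuCl2(H2IMes)(=CH-C6H4-2-O-iPr) (15 mol%), 1,4-benzoquinone, toluene (1 mM), 80 °C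
Reagents that add atoms: none
Why: Ring-closing metathesis between the terminal vinyl on the oxirane and the 1,1-disubstituted C10 olefin expels ethene, the ten-membered ring accepting the trisubstituted alkene only with C2 and C9 cis, while the electron-poor α-methylene lactone stays out of the catalytic cycle.

Step 24
Reactants: 33 (1(10)Z,2R,3R,4R,5R,6S,7S,8S,9S)-9-acetoxy-14-[(tert-butyldiphenylsilyl)oxy]-2,3:4,5-diepoxy-8-[(triethylsilyl)oxy]germacra-1(10),11(13)-dien-12,6-olide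
Product: 34 (1(10)Z,2R,3R,4R,5R,6S,7R,8S,9S)-9-acetoxy-2,3:4,5-diepoxy-8,14-dihydroxygermacra-1(10),11(13)-dien-12,6-olide
Conditions: Bu4NF/AcOH 1:1, THF, 0 °C to 20 °C
Reagents that add atoms: none
Why: Acetic acid-buffered fluoride desilylation removes both silyl ethers without acid (oxiranes survive) and without free alkoxide (acetate and lactone stay in place).

Step 25
Reactants: 34 (1(10)Z,2R,3R,4R,5R,6S,7R,8S,9S)-9-acetoxy-2,3:4,5-diepoxy-8,14-dihydroxygermacra-1(10),11(13)-dien-12,6-olide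
Product: 35 (1(10)E,2R,3R,4R,5R,6S,7R,8S,9S)-9-acetoxy-2,3:4,5-diepoxy-8-hydroxy-14-oxogermacra-1(10),11(13)-dien-12,6-olide
Conditions: MnO2, CH2Cl2, 20 °C
Reagents that add atoms: none
Why: MnO2 oxidises only the primary allylic C14 alcohol to the enal and leaves the non-allylic secondary C8 alcohol untouched (the E/Z letter changes only by priority).

Step 26
Reactants: 35 (1(10)E,2R,3R,4R,5R,6S,7R,8S,9S)-9-acetoxy-2,3:4,5-diepoxy-8-hydroxy-14-oxogermacra-1(10),11(13)-dien-12,6-olide; 27 (2R,3R)-2,3-dimethyloxirane-2-carboxylic acid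
Product: 37 (1(10)E,2R,3R,4R,5R,6S,7R,8S,9S)-9-acetoxy-8-{[(2R,3R)-2,3-dimethyloxiran-2-yl]carbonyloxy}-2,3:4,5-diepoxy-14-oxogermacra-1(10),11(13)-dien-12,6-olide, via mixed trichlorobenzoic anhydride 36 (not isolated)
Conditions: 27, 2,4,6-trichlorobenzoyl chloride, Et3N, toluene, 20 °C; then 35, DMAP, toluene, 20 °C
Reagents that add atoms: none
Why: Yamaguchi esterification acylates the hindered C8 alcohol with the hindered glycidic acid through its mixed anhydride and an acylpyridinium, with retention at C8 and no risk to the enal or oxiranes.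

Step 27
Reactants: 37 (1(10)E,2R,3R,4R,5R,6S,7R,8S,9S)-9-acetoxy-8-{[(2R,3R)-2,3-dimethyloxiran-2-yl]carbonyloxy}-2,3:4,5-diepoxy-14-oxogermacra-1(10),11(13)-dien-12,6-olide
Product: 38 target
Conditions: NaClO2, NaH2PO4, 2-methylbut-2-ene, t-BuOH/H2O, 0 °C
Reagents that add atoms: sodium chlorite ([Na+].[O-]Cl=O)
Why: Pinnick (Lindgren–Kraus) oxidation converts the α,β-unsaturated aldehyde into the carboxylic acid at pH about 4 with a hypochlorite scavenger, conditions that esters, oxiranes and the α-methylene lactone tolerate, so no protecting group has to be removed after the acid is formed.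

## Compound list

1 | (tert-butyldimethylsilyloxy)acetaldehyde | O=CCO[Si](C)(C)C(C)(C)C | starting material
2 | ethyl 2-[bis(2,2,2-trifluoroethoxy)phosphoryl]propanoate | CCOC(=O)C(C)P(=O)(OCC(F)(F)F)OCC(F)(F)F | starting material
3 | ethyl (2Z)-4-[(tert-butyldimethylsilyl)oxy]-2-methylbut-2-enoate | CCOC(=O)/C(C)=C\CO[Si](C)(C)C(C)(C)C | intermediate
4 | (2Z)-4-[(tert-butyldimethylsilyl)oxy]-2-methylbut-2-en-1-ol | OC/C(C)=C\CO[Si](C)(C)C(C)(C)C | intermediate
5 | (2Z)-4-[(tert-butyldimethylsilyl)oxy]-2-methylbut-2-enal | O=C/C(C)=C\CO[Si](C)(C)C(C)(C)C | intermediate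
6 | allyl chloride | C=CCCl | starting material
7 | (Z)-(3-chloroprop-2-en-1-yl)diisopinocampheylborane, Ipc groups from (−)-α-pinene | Cl/C=C\CB([C@H]1C[C@H]2C[C@@H]([C@@H]1C)C2(C)C)[C@H]1C[C@H]2C[C@@H]([C@@H]1C)C2(C)C | intermediate (not isolated)
8 | (3S,4S,5Z)-7-[(tert-butyldimethylsilyl)oxy]-3-chloro-5-methylhepta-1,5-dien-4-ol | CC(C)(C)[Si](C)(C)OC/C=C(/C)[C@H](O)[C@@H](Cl)C=C | intermediate
9 | tert-butyl({(2Z)-3-[(2S,3R)-3-ethenyloxiran-2-yl]but-2-en-1-yl}oxy)dimethylsilane | CC(C)(C)[Si](C)(C)OC/C=C(/C)[C@@H]1O[C@@H]1C=C | intermediate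
10 | (2Z)-3-[(2S,3R)-3-ethenyloxiran-2-yl]but-2-en-1-ol | OC/C=C(/C)[C@@H]1O[C@@H]1C=C | intermediate
11 | (2Z)-3-[(2S,3R)-3-ethenyloxiran-2-yl]but-2-enal (fragment A) | O=C/C=C(/C)[C@@H]1O[C@@H]1C=C | intermediate
12 | 2-methylidenepropane-1,3-diol | C=C(CO)CO | starting material
13 | 2-{[(tert-butyldiphenylsilyl)oxy]methyl}prop-2-en-1-ol | C=C(CO)CO[Si](c1ccccc1)(c1ccccc1)C(C)(C)C | intermediate
14 | 2-{[(tert-butyldiphenylsilyl)oxy]methyl}prop-2-enal | C=C(C=O)CO[Si](c1ccccc1)(c1ccccc1)C(C)(C)C | intermediate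
15 | allyl alcohol | C=CCO | starting material
16 | 3-(methoxymethoxy)prop-1-ene | C=CCOCOC | intermediate
17 | [(Z)-3-(methoxymethoxy)prop-2-en-1-yl]diisopinocampheylborane, Ipc groups from (−)-α-pinene | COCO/C=C\CB([C@H]1C[C@H]2C[C@@H]([C@@H]1C)C2(C)C)[C@H]1C[C@H]2C[C@@H]([C@@H]1C)C2(C)C | intermediate (not isolated)
18 | (3S,4S)-2-{[(tert-butyldiphenylsilyl)oxy]methyl}-4-(methoxymethoxy)hexa-1,5-dien-3-ol | C=C[C@H](OCOC)[C@@H](O)C(=C)CO[Si](c1ccccc1)(c1ccccc1)C(C)(C)C | intermediate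
19 | 2-(bromomethyl)prop-2-enoic acid | C=C(CBr)C(=O)O | starting material
20 | (3S,4S)-2-{[(tert-butyldiphenylsilyl)oxy]methyl}-4-(methoxymethoxy)hexa-1,5-dien-3-yl 2-(bromomethyl)prop-2-enoate | C=C[C@H](OCOC)[C@@H](OC(=O)C(=C)CBr)C(=C)CO[Si](c1ccccc1)(c1ccccc1)C(C)(C)C | intermediate
21 | (5S,6S)-3-(bromomethyl)-6-(3-{[tert-butyl(diphenyl)silyl]oxy}prop-1-en-2-yl)-5-(methoxymethoxy)-5,6-dihydro-2H-pyran-2-one | O=C1O[C@@H](C(=C)CO[Si](c2ccccc2)(c2ccccc2)C(C)(C)C)[C@@H](OCOC)C=C1CBr | intermediate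
22 | (5S,6S)-3-(bromomethyl)-6-(3-{[tert-butyl(diphenyl)silyl]oxy}prop-1-en-2-yl)-5-hydroxy-5,6-dihydro-2H-pyran-2-one | O=C1O[C@@H](C(=C)CO[Si](c2ccccc2)(c2ccccc2)C(C)(C)C)[C@@H](O)C=C1CBr | intermediate
23 | (5S,6S)-3-(bromomethyl)-6-(3-{[tert-butyl(diphenyl)silyl]oxy}prop-1-en-2-yl)-5-[(triethylsilyl)oxy]-5,6-dihydro-2H-pyran-2-one (fragment B) | O=C1O[C@@H](C(=C)CO[Si](c2ccccc2)(c2ccccc2)C(C)(C)C)[C@@H](O[Si](CC)(CC)CC)C=C1CBr | intermediate
24 | angelic acid, (2Z)-2-methylbut-2-enoic acid | C/C=C(/C)C(=O)O | starting material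
25 | (2Z)-2-methylbut-2-en-1-ol | C/C=C(/C)CO | intermediate
26 | [(2S,3R)-2,3-dimethyloxiran-2-yl]methanol | OC[C@]1(C)O[C@@H]1C | intermediate
27 | (2R,3R)-2,3-dimethyloxirane-2-carboxylic acid (epoxyangelic acid) | OC(=O)[C@]1(C)O[C@@H]1C | intermediate
28 | allylzinc bromide from 23, bromo{[(5S,6S)-6-(3-{[tert-butyl(diphenyl)silyl]oxy}prop-1-en-2-yl)-2-oxo-5-[(triethylsilyl)oxy]-5,6-dihydro-2H-pyran-3-yl]methyl}zinc | O=C1O[C@@H](C(=C)CO[Si](c2ccccc2)(c2ccccc2)C(C)(C)C)[C@@H](O[Si](CC)(CC)CC)C=C1C[Zn]Br | intermediate (not isolated)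
29 | (4S,5S,6S)-6-(3-{[tert-butyl(diphenyl)silyl]oxy}prop-1-en-2-yl)-4-{(1R,2Z)-3-[(2S,3R)-3-ethenyloxiran-2-yl]-1-hydroxybut-2-en-1-yl}-3-methylidene-5-[(triethylsilyl)oxy]oxan-2-one | C=C1C(=O)O[C@@H](C(=C)CO[Si](c2ccccc2)(c2ccccc2)C(C)(C)C)[C@@H](O[Si](CC)(CC)CC)[C@@H]1[C@H](O)/C=C(/C)[C@@H]1O[C@@H]1C=C | intermediate
30 | (4S,5S,6S)-6-(3-{[tert-butyl(diphenyl)silyl]oxy}prop-1-en-2-yl)-4-[(S)-{(2R,3R)-3-[(2R,3R)-3-ethenyloxiran-2-yl]-3-methyloxiran-2-yl}(hydroxy)methyl]-3-methylidene-5-[(triethylsilyl)oxy]oxan-2-one | C=C1C(=O)O[C@@H](C(=C)CO[Si](c2ccccc2)(c2ccccc2)C(C)(C)C)[C@@H](O[Si](CC)(CC)CC)[C@@H]1[C@H](O)[C@H]1O[C@@]1(C)[C@@H]1O[C@@H]1C=C | intermediate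
31 | (4S,5S)-4-{(1S,2S)-3-({[tert-butyl(diphenyl)silyl]oxy}methyl)-2-hydroxy-1-[(triethylsilyl)oxy]but-3-en-1-yl}-5-{(2R,3R)-3-[(2R,3R)-3-ethenyloxiran-2-yl]-3-methyloxiran-2-yl}-3-methylideneoxolan-2-one | C=C1C(=O)O[C@H]([C@H]2O[C@@]2(C)[C@@H]2O[C@@H]2C=C)[C@H]1[C@H](O[Si](CC)(CC)CC)[C@@H](O)C(=C)CO[Si](c1ccccc1)(c1ccccc1)C(C)(C)C | intermediate
32 | (4S,5S)-4-{(1S,2S)-2-acetoxy-3-({[tert-butyl(diphenyl)silyl]oxy}methyl)-1-[(triethylsilyl)oxy]but-3-en-1-yl}-5-{(2R,3R)-3-[(2R,3R)-3-ethenyloxiran-2-yl]-3-methyloxiran-2-yl}-3-methylideneoxolan-2-one | C=C1C(=O)O[C@H]([C@H]2O[C@@]2(C)[C@@H]2O[C@@H]2C=C)[C@H]1[C@H](O[Si](CC)(CC)CC)[C@@H](OC(C)=O)C(=C)CO[Si](c1ccccc1)(c1ccccc1)C(C)(C)C | intermediate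
33 | (1(10)Z,2R,3R,4R,5R,6S,7S,8S,9S)-9-acetoxy-14-[(tert-butyldiphenylsilyl)oxy]-2,3:4,5-diepoxy-8-[(triethylsilyl)oxy]germacra-1(10),11(13)-dien-12,6-olide | C=C1C(=O)O[C@H]2[C@H]1[C@H](O[Si](CC)(CC)CC)[C@@H](OC(C)=O)/C(CO[Si](c1ccccc1)(c1ccccc1)C(C)(C)C)=C\[C@H]1O[C@H]1[C@]1(C)O[C@H]21 | intermediate
34 | (1(10)Z,2R,3R,4R,5R,6S,7R,8S,9S)-9-acetoxy-2,3:4,5-diepoxy-8,14-dihydroxygermacra-1(10),11(13)-dien-12,6-olide | C=C1C(=O)O[C@H]2[C@H]1[C@H](O)[C@@H](OC(C)=O)/C(CO)=C\[C@H]1O[C@H]1[C@]1(C)O[C@H]21 | intermediate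
35 | (1(10)E,2R,3R,4R,5R,6S,7R,8S,9S)-9-acetoxy-2,3:4,5-diepoxy-8-hydroxy-14-oxogermacra-1(10),11(13)-dien-12,6-olide | C=C1C(=O)O[C@H]2[C@H]1[C@H](O)[C@@H](OC(C)=O)/C(C=O)=C\[C@H]1O[C@H]1[C@]1(C)O[C@H]21 | intermediate
36 | (2R,3R)-2,3-dimethyloxirane-2-carboxylic 2,4,6-trichlorobenzoic anhydride | O=C(OC(=O)[C@]1(C)O[C@@H]1C)c1c(Cl)cc(Cl)cc1Cl | intermediate (not isolated)
37 | (1(10)E,2R,3R,4R,5R,6S,7R,8S,9S)-9-acetoxy-8-{[(2R,3R)-2,3-dimethyloxiran-2-yl]carbonyloxy}-2,3:4,5-diepoxy-14-oxogermacra-1(10),11(13)-dien-12,6-olide | C=C1C(=O)O[C@H]2[C@H]1[C@H](OC(=O)[C@]1(C)O[C@@H]1C)[C@@H](OC(C)=O)/C(C=O)=C\[C@H]1O[C@H]1[C@]1(C)O[C@H]21 | intermediate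
38 | target | C=C1C(=O)O[C@H]2[C@H]1[C@H](OC(=O)[C@]1(C)O[C@@H]1C)[C@@H](OC(C)=O)/C(C(=O)O)=C\[C@H]1O[C@H]1[C@]1(C)O[C@H]21 | target

## Step count and risks

Total step count: 27. Longest linear sequence: 16 steps (12 → 13 → 14 → 18 → 20 → 21 → 22 → 23 → 29 → 30 → 31 → 32 → 33 → 34 → 35 → 37 → 38; the chain from 1 through fragment A is equally long).

The three steps most likely to fail:

Step 19 (fragment union). The risks are incomplete simple or facial diastereoselection, loss of the acid- and reduction-sensitive vinyloxirane of 11 to zinc metal or zinc halide, and opening of the allylic oxirane by the new C6 oxygen, which sits cis to it, so 29 is taken straight into step 20. The fallback sets out from 23 and comes back at 29. The bromide 23 is borylated with bis(pinacolato)diboron and Pd2(dba)3 (a zerovalent palladium source) in toluene at 50 °C to the isolable allylboronate (5S,6S)-6-(3-{[tert-butyl(diphenyl)silyl]oxy}prop-1-en-2-yl)-3-[(4,4,5,5-tetramethyl-1,3,2-dioxaborolan-2-yl)methyl]-5-[(triethylsilyl)oxy]-5,6-dihydro-2H-pyran-2-one F1. Allylboration of 11 with F1 (toluene, 40 °C, several days, no reducing metal and no metal halide) runs through the same ring-locked chair transition state, and hydrolysis of the borate on work-up gives 29.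

Step 23 (macrocyclic ring-closing metathesis). The 1,1-disubstituted C10 olefin is flanked by an allylic acetate and an allylic silyl ether and may not take up the carbene, so the vinyl oxirane end would oligomerise. The fallback sets out from 31 and comes back at 33. It changes the substrate and the order of events instead of the catalyst: the ring is closed on the free C9 carbinol 31, because a free allylic hydroxyl accelerates carbene transfer to the neighbouring hindered olefin whereas an allylic acetate retards it. This gives the macrocyclic alcohol (1(10)Z,2R,3R,4R,5R,6S,7S,8S,9S)-14-[(tert-butyldiphenylsilyl)oxy]-2,3:4,5-diepoxy-9-hydroxy-8-[(triethylsilyl)oxy]germacra-1(10),11(13)-dien-12,6-olide F2, which is then acetylated (Ac2O, pyridine, DMAP) to 33.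

Step 24 (double desilylation next to the C9 acetate). Under fluoride the freed O8 can take the acetyl group from O9 or attack the lactone. The fallback sets out from 33 and comes back at 37. Only the triethylsilyl group is removed (HF·pyridine, pyridine, THF, 0 °C) to give (1(10)Z,2R,3R,4R,5R,6S,7R,8S,9S)-9-acetoxy-14-[(tert-butyldiphenylsilyl)oxy]-2,3:4,5-diepoxy-8-hydroxygermacra-1(10),11(13)-dien-12,6-olide F3. F3 is esterified at once with 27 under the conditions of step 26 to (1(10)Z,2R,3R,4R,5R,6S,7R,8S,9S)-9-acetoxy-14-[(tert-butyldiphenylsilyl)oxy]-8-{[(2R,3R)-2,3-dimethyloxiran-2-yl]carbonyloxy}-2,3:4,5-diepoxygermacra-1(10),11(13)-dien-12,6-olide F4. Only then is the primary silyl ether cleaved (Bu4NF/AcOH, THF) to (1(10)Z,2R,3R,4R,5R,6S,7R,8S,9S)-9-acetoxy-8-{[(2R,3R)-2,3-dimethyloxiran-2-yl]carbonyloxy}-2,3:4,5-diepoxy-14-hydroxygermacra-1(10),11(13)-dien-12,6-olide F5, so no free secondary hydroxyl ever meets fluoride. MnO2 oxidation of F5 gives 37.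

## Further compounds

F1 | step 19 | (5S,6S)-6-(3-{[tert-butyl(diphenyl)silyl]oxy}prop-1-en-2-yl)-3-[(4,4,5,5-tetramethyl-1,3,2-dioxaborolan-2-yl)methyl]-5-[(triethylsilyl)oxy]-5,6-dihydro-2H-pyran-2-one | O=C1O[C@@H](C(=C)CO[Si](c2ccccc2)(c2ccccc2)C(C)(C)C)[C@@H](O[Si](CC)(CC)CC)C=C1CB1OC(C)(C)C(C)(C)O1
F2 | step 23 | (1(10)Z,2R,3R,4R,5R,6S,7S,8S,9S)-14-[(tert-butyldiphenylsilyl)oxy]-2,3:4,5-diepoxy-9-hydroxy-8-[(triethylsilyl)oxy]germacra-1(10),11(13)-dien-12,6-olide | C=C1C(=O)O[C@H]2[C@H]1[C@H](O[Si](CC)(CC)CC)[C@@H](O)/C(CO[Si](c1ccccc1)(c1ccccc1)C(C)(C)C)=C\[C@H]1O[C@H]1[C@]1(C)O[C@H]21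
F3 | step 24 | (1(10)Z,2R,3R,4R,5R,6S,7R,8S,9S)-9-acetoxy-14-[(tert-butyldiphenylsilyl)oxy]-2,3:4,5-diepoxy-8-hydroxygermacra-1(10),11(13)-dien-12,6-olide | C=C1C(=O)O[C@H]2[C@H]1[C@H](O)[C@@H](OC(C)=O)/C(CO[Si](c1ccccc1)(c1ccccc1)C(C)(C)C)=C\[C@H]1O[C@H]1[C@]1(C)O[C@H]21
F4 | step 24 | (1(10)Z,2R,3R,4R,5R,6S,7R,8S,9S)-9-acetoxy-14-[(tert-butyldiphenylsilyl)oxy]-8-{[(2R,3R)-2,3-dimethyloxiran-2-yl]carbonyloxy}-2,3:4,5-diepoxygermacra-1(10),11(13)-dien-12,6-olide | C=C1C(=O)O[C@H]2[C@H]1[C@H](OC(=O)[C@]1(C)O[C@@H]1C)[C@@H](OC(C)=O)/C(CO[Si](c1ccccc1)(c1ccccc1)C(C)(C)C)=C\[C@H]1O[C@H]1[C@]1(C)O[C@H]21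
F5 | step 24 | (1(10)Z,2R,3R,4R,5R,6S,7R,8S,9S)-9-acetoxy-8-{[(2R,3R)-2,3-dimethyloxiran-2-yl]carbonyloxy}-2,3:4,5-diepoxy-14-hydroxygermacra-1(10),11(13)-dien-12,6-olide | C=C1C(=O)O[C@H]2[C@H]1[C@H](OC(=O)[C@]1(C)O[C@@H]1C)[C@@H](OC(C)=O)/C(CO)=C\[C@H]1O[C@H]1[C@]1(C)O[C@H]21
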